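The route rests on disconnecting C7–C7a of the hexahydroindene core (indene numbering). In the six-membered ring the gem-dimethyl carbon C7 is bonded to the methyl-bearing fusion carbon C7a, the pattern left when a tertiary radical adds to the β-carbon of a β-methyl cyclopentenone. An iron hydride converts a pendant isopropenyl group into that radical, which closes the six-membered ring 6-exo onto the five-membered enone, joining the two fully substituted carbons and fixing the cis ring fusion in one operation. The precursor is an enantioenriched cyclopent-2-enone with a silyloxypropyl arm at C2, the methyl at C3 and the 4-methylpent-4-enyl tether on the C4 stereocentre.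

Key step: step 9

Assumption: the gold-catalysed closure in step 6 is taken to occur anti to the departing pivalate, so that the (3S)-pivalate 9 gives the (4S)-enone 11; the ligand antipode in step 4 is chosen to match, and 16 and 18, expected as C1 epimer mixtures, are drawn as the (1R) epimer.

Step 1
Reactants: 1 ethyl 5-oxohexanoate
Product: 2 ethyl 5-methylhex-5-enoate
Conditions: MePPh3Br, KOtBu, THF, 0 °C to rt
Reagents that add atoms: methyltriphenylphosphonium bromide, C[P+](c1ccccc1)(c1ccccc1)c1ccccc1.[Br-]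
Why: Wittig methylenation; the non-stabilised ylide attacks the ketone much faster than the ester and installs the isopropenyl group that later becomes C7 with its two methyl groups.

Step 2
Reactants: 2 ethyl 5-methylhex-5-enoate
Product: 3 5-methylhex-5-enal
Conditions: i-Bu2AlH (1.05 equiv), CH2Cl2, −78 °C; aq. Rochelle salt
Reagents that add atoms: none
Why: Partial ester reduction; at −78 °C the aluminium hemiacetal should persist until work-up, so the aldehyde is released without over-reduction and the isolated alkene is untouched.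

Step 3
Reactants: 3 5-methylhex-5-enal; 4 2-(triphenylphosphoranylidene)propanal
Product: 5 (2E)-2,7-dimethylocta-2,7-dienal
Conditions: toluene, 90 °C
Reagents that add atoms: none
Why: Wittig olefination with a stabilised formyl ylide, which reacts with the unhindered aldehyde only and should give the (E)-2-methyl enal.

Step 4
Reactants: 5 (2E)-2,7-dimethylocta-2,7-dienal; 6 ethynyltrimethylsilane
Product: 8 (3S,4E)-4,9-dimethyldeca-4,9-dien-1-yn-3-ol, via C-silyl alkynol 7 (not isolated)
Conditions: ProPhenol (10 mol%, antipode giving the 3R silyl carbinol), Me2Zn, toluene, 0 °C; then K2CO3 (cat.), MeOH, rt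
Reagents that add atoms: none
Why: Catalytic asymmetric zinc-alkynylide addition to an aldehyde, a reaction type that suits α-substituted enals; the chiral dizinc pocket selects the aldehyde face and sets C3, and methanolysis of the C–Si bond frees the terminal alkyne needed for gold catalysis.

Step 5
Reactants: 8 (3S,4E)-4,9-dimethyldeca-4,9-dien-1-yn-3-ol
Product: 9 (3S,4E)-4,9-dimethyldeca-4,9-dien-1-yn-3-yl 2,2-dimethylpropanoate
Conditions: PivCl, Et3N, DMAP (cat.), CH2Cl2, 0 °C to rt
Reagents that add atoms: pivaloyl chloride, CC(C)(C)C(=O)Cl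
Why: DMAP-catalysed acylation of the secondary alcohol, which leaves the stereocentre untouched and installs the migrating group for the next step.

Step 6
Reactants: 9 (3S,4E)-4,9-dimethyldeca-4,9-dien-1-yn-3-yl 2,2-dimethylpropanoate
Product: 11 (4S)-3-methyl-4-(4-methylpent-4-en-1-yl)cyclopent-2-en-1-one, via cyclopentadienyl pivalate 10 (not isolated)
Conditions: Ph3PAuCl (5 mol%), AgSbF6 (5 mol%), wet MeCN, −20 °C
Reagents that add atoms: none
Why: Gold-catalysed Rautenstrauch rearrangement; 1,2-acyloxy shift on the alkyne activated by monovalent gold and ring closure anti to the departing C–O bond should transfer the carbinol chirality to ring carbon C4, and water then hydrolyses the dienyl ester to the enone, whose oxygen is the migrated ester oxygen.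

Step 7
Reactants: 11 (4S)-3-methyl-4-(4-methylpent-4-en-1-yl)cyclopent-2-en-1-one
Product: 12 (4S)-2-iodo-3-methyl-4-(4-methylpent-4-en-1-yl)cyclopent-2-en-1-one
Conditions: I2, pyridine, CH2Cl2, 0 °C to rt; aq. Na2S2O3
Reagents that add atoms: iodine, II
Why: Pyridine-mediated α-iodination of an enone (conjugate addition of pyridine, iodination, elimination); the enone is the only site that reacts irreversibly, and iodine taken up reversibly by the isolated alkene is returned on thiosulfate work-up.

Step 8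
Reactants: 13 tert-butyldimethyl(prop-2-en-1-yloxy)silane; 12 (4S)-2-iodo-3-methyl-4-(4-methylpent-4-en-1-yl)cyclopent-2-en-1-one
Product: 15 (4S)-2-[3-(tert-butyldimethylsilyloxy)propyl]-3-methyl-4-(4-methylpent-4-en-1-yl)cyclopent-2-en-1-one, via B-alkyl-9-BBN 14 (not isolated)
Conditions: 13 (1.6 equiv), 9-BBN (1.5 equiv), THF, rt; then 12, PdCl2(dppf) (5 mol%), AsPh3, Cs2CO3, DMF/THF/H2O, rt
Reagents that add atoms: none
Why: B-alkyl Suzuki–Miyaura coupling; 9-BBN hydroborates the allyl ether at its terminus and the primary alkylborane couples with the α-iodoenone at room temperature, while the excess of 13 over 9-BBN leaves no B–H to attack the isopropenyl group.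

Step 9
Reactants: 15 (4S)-2-[3-(tert-butyldimethylsilyloxy)propyl]-3-methyl-4-(4-methylpent-4-en-1-yl)cyclopent-2-en-1-one
Product: 16 (3aS,7aS)-1-[3-(tert-butyldimethylsilyloxy)propyl]-7,7,7a-trimethyloctahydro-2H-inden-2-one (cis-fused; C1 epimers)
Conditions: Fe(acac)3 (0.5 equiv), PhSiH3 (2.5 equiv, slow addition), EtOH/(CH2OH)2 5:1, 0.01 M, 60 °C, argon
Reagents that add atoms: none
Why: An iron hydride formed from Fe(acac)3 and the silane transfers a hydrogen atom to the terminal CH2 of the isopropenyl group, giving the tertiary radical that becomes C7; this nucleophilic radical adds to the electron-poor β-carbon of the enone, and the α-keto radical is then reduced by divalent iron to the enolate and protonated by ethanol. The closest known reaction type is the iron/silane hydrogen-atom-transfer reductive olefin–enone coupling, which is established for joining two fully substituted carbons because the early transition state of radical addition tolerates crowding. The six-membered ring closes in the 6-exo-trig mode, since attack at the α-carbon (7-endo) is polarity-mismatched and more strained. The new quaternary centre C7a is controlled by the C4 stereocentre of 15 (future C3a): the three-carbon tether reaches the enone only on the face it occupies, so the fusion is cis with C3a–H and the C7a methyl on the same side, whereas C1 arises from unselective protonation and is left as a mixture because it is planarised again in step 11. The step needs hydrogen-atom transfer to the 1,1-disubstituted alkene only (the tetrasubstituted enone is inert to the iron hydride) and cyclisation faster than reduction of the radical, which high dilution and slow silane addition favour.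

Step 10
Reactants: 16 (3aS,7aS)-1-[3-(tert-butyldimethylsilyloxy)propyl]-7,7,7a-trimethyloctahydro-2H-inden-2-one
Product: 18 (7aS)-1-[3-(tert-butyldimethylsilyloxy)propyl]-7,7,7a-trimethyl-1,4,5,6,7,7a-hexahydro-2H-inden-2-one (C1 epimers), via trimethylsilyl enol ether 17 (not isolated)
Conditions: LiN(i-Pr)2, Me3SiCl, THF, −78 °C; then Pd(OAc)2 (1.1 equiv), MeCN, rt
Reagents that add atoms: none
Why: Saegusa–Ito dehydrogenation; kinetic deprotonation with in-situ silylation occurs at the unhindered C3 methylene, not at the neopentyl-type C1–H, and divalent palladium converts the silyl enol ether into the enone by β-hydride loss from C3a, which erases that stereocentre as planned.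

Step 11
Reactants: 18 (7aS)-1-[3-(tert-butyldimethylsilyloxy)propyl]-7,7,7a-trimethyl-1,4,5,6,7,7a-hexahydro-2H-inden-2-one
Product: 20 (1S,7aS)-1-[3-(tert-butyldimethylsilyloxy)propyl]-1,7,7,7a-tetramethyl-1,4,5,6,7,7a-hexahydro-2H-inden-2-one, via lithium enolate 19 (not isolated)
Conditions: LiN(i-Pr)2 (1.05 equiv), THF, −78 °C; then MeI, DMPU, −78 to −20 °C
Reagents that add atoms: iodomethane, CI
Why: Kinetic α′-alkylation of an enone; with C3 now sp2 the amide base should form the cross-conjugated C1 enolate, and iodomethane should attack its top face, syn to the C7a methyl and anti to the much bulkier C7 quaternary carbon, so both C1 epimers converge on one quaternary centre with the new methyl cis to the angular methyl.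

Step 12
Reactants: 20 (1S,7aS)-1-[3-(tert-butyldimethylsilyloxy)propyl]-1,7,7,7a-tetramethyl-1,4,5,6,7,7a-hexahydro-2H-inden-2-one
Product: 22 (1S,7aS)-1-[3-(tert-butyldimethylsilyloxy)propyl]-1,7,7,7a-tetramethyl-1,3,5,6,7,7a-hexahydro-2H-inden-2-one, via potassium dienolate 21 (not isolated)
Conditions: KN(SiMe3)2, THF, −78 to −40 °C; then AcOH, −78 °C
Reagents that add atoms: none
Why: Deconjugation of an enone through its extended dienolate; with no α′-hydrogen left the base removes a γ-hydrogen at C4, and kinetic protonation at the α-carbon C3 places the double bond at C3a=C4.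

Step 13
Reactants: 22 (1S,7aS)-1-[3-(tert-butyldimethylsilyloxy)propyl]-1,7,7,7a-tetramethyl-1,3,5,6,7,7a-hexahydro-2H-inden-2-one
Product: 23 tert-butyl{3-[(1R,7aS)-1,7,7,7a-tetramethyl-2-methylidene-2,3,5,6,7,7a-hexahydro-1H-inden-1-yl]propoxy}dimethylsilane
Conditions: Zn, CH2Br2, TiCl4 (reagent pre-formed), THF/CH2Cl2, 0 °C to rt
Reagents that add atoms: dibromomethane, BrCBr
Why: Takai–Lombardo methylenation; the non-basic zinc/titanium methylene reagent should add to the hindered, easily enolised ketone without moving the β,γ-double bond back into conjugation, and the silyl ether tolerates it.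

Step 14
Reactants: 23 tert-butyl{3-[(1R,7aS)-1,7,7,7a-tetramethyl-2-methylidene-2,3,5,6,7,7a-hexahydro-1H-inden-1-yl]propoxy}dimethylsilane
Product: 24 3-[(1R,7aS)-1,7,7,7a-tetramethyl-2-methylidene-2,3,5,6,7,7a-hexahydro-1H-inden-1-yl]propan-1-ol
Conditions: Bu4NF, THF, 0 °C to rt
Reagents that add atoms: none
Why: Fluoride-induced silyl ether cleavage, driven by the Si–F bond; nothing else in the molecule is sensitive to fluoride.

Step 15
Reactants: 24 3-[(1R,7aS)-1,7,7,7a-tetramethyl-2-methylidene-2,3,5,6,7,7a-hexahydro-1H-inden-1-yl]propan-1-ol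
Product: 25 3-[(1R,7aS)-1,7,7,7a-tetramethyl-2-methylidene-2,3,5,6,7,7a-hexahydro-1H-inden-1-yl]propanal
Conditions: Dess–Martin periodinane, NaHCO3, CH2Cl2, 0 °C to rt
Reagents that add atoms: none
Why: Dess–Martin oxidation of the primary alcohol to the aldehyde under buffered, near-neutral conditions that leave the skipped diene in place.

Step 16
Reactants: 25 3-[(1R,7aS)-1,7,7,7a-tetramethyl-2-methylidene-2,3,5,6,7,7a-hexahydro-1H-inden-1-yl]propanal; 26 ethyl 2-[bis(2,2,2-trifluoroethoxy)phosphoryl]propanoate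
Product: 27 ethyl (2Z)-2-methyl-5-[(1R,7aS)-1,7,7,7a-tetramethyl-2-methylidene-2,3,5,6,7,7a-hexahydro-1H-inden-1-yl]pent-2-enoate
Conditions: KN(SiMe3)2, 18-crown-6, THF, −78 °C
Reagents that add atoms: none
Why: Still–Gennari olefination; the trifluoroethyl phosphonate anion with a dissociated potassium counter-ion eliminates rapidly from the kinetic adduct and should give the (Z)-2-methyl enoate, with ester and chain on the same side.

Step 17
Reactants: 27 ethyl (2Z)-2-methyl-5-[(1R,7aS)-1,7,7,7a-tetramethyl-2-methylidene-2,3,5,6,7,7a-hexahydro-1H-inden-1-yl]pent-2-enoate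
Product: 28 (2Z)-2-methyl-5-[(1R,7aS)-1,7,7,7a-tetramethyl-2-methylidene-2,3,5,6,7,7a-hexahydro-1H-inden-1-yl]pent-2-en-1-ol
Conditions: i-Bu2AlH (2.5 equiv), CH2Cl2, −78 °C; aq. Rochelle salt
Reagents that add atoms: none
Why: 1,2-Reduction of the α,β-unsaturated ester to the allylic alcohol by the aluminium hydride, with the Z geometry retained.

Step 18
Reactants: 28 (2Z)-2-methyl-5-[(1R,7aS)-1,7,7,7a-tetramethyl-2-methylidene-2,3,5,6,7,7a-hexahydro-1H-inden-1-yl]pent-2-en-1-ol
Product: 29 (2Z)-2-methyl-5-[(1R,7aS)-1,7,7,7a-tetramethyl-2-methylidene-2,3,5,6,7,7a-hexahydro-1H-inden-1-yl]pent-2-en-1-yl acetate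
Conditions: Ac2O, pyridine, DMAP (cat.), CH2Cl2, 0 °C to rt
Reagents that add atoms: acetic anhydride, CC(=O)OC(C)=O
Why: DMAP-catalysed acetylation of the primary allylic alcohol.

Step 19
Reactants: 29 (2Z)-2-methyl-5-[(1R,7aS)-1,7,7,7a-tetramethyl-2-methylidene-2,3,5,6,7,7a-hexahydro-1H-inden-1-yl]pent-2-en-1-yl acetate
Product: 31 (2Z)-5-[(1R,2R,7aS)-2-(hydroxymethyl)-1,7,7,7a-tetramethyl-2,3,5,6,7,7a-hexahydro-1H-inden-1-yl]-2-methylpent-2-en-1-yl acetate, via trialkylborane 30 (not isolated)
Conditions: 9-BBN, THF, 0 °C to rt; then NaBO3·4H2O, H2O, rt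
Reagents that add atoms: sodium perborate, [Na+].[Na+].O[B-]1(O)OO[B-](O)(O)OO1
Why: Hydroboration–oxidation; 9-BBN adds anti-Markovnikov to the 1,1-disubstituted exocyclic alkene much faster than to the two trisubstituted alkenes and spares the acetate, perborate oxidises the C–B bond without hydrolysing the ester, and hydrogen should reach C2 from the less hindered top face (the side of the two methyl groups), leaving CH2OH cis to the side chain until the next step corrects C2.

Step 20
Reactants: 31 (2Z)-5-[(1R,2R,7aS)-2-(hydroxymethyl)-1,7,7,7a-tetramethyl-2,3,5,6,7,7a-hexahydro-1H-inden-1-yl]-2-methylpent-2-en-1-yl acetate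
Product: 33 (2Z)-5-[(1R,2S,7aS)-2-formyl-1,7,7,7a-tetramethyl-2,3,5,6,7,7a-hexahydro-1H-inden-1-yl]-2-methylpent-2-en-1-yl acetate, via C2-epimeric aldehyde 32 (not isolated)
Conditions: Dess–Martin periodinane, NaHCO3, CH2Cl2, 0 °C; then DBU (cat.), CH2Cl2, rt
Reagents that add atoms: none
Why: Dess–Martin oxidation followed by base-mediated epimerisation of the aldehyde α-centre through its enolate; at equilibrium the formyl group should sit on the less hindered top face, cis to the C1 and C7a methyl groups and trans to the C1 side chain and the C7 quaternary carbon, which is the (2S) configuration of the target.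

Step 21
Reactants: 33 (2Z)-5-[(1R,2S,7aS)-2-formyl-1,7,7,7a-tetramethyl-2,3,5,6,7,7a-hexahydro-1H-inden-1-yl]-2-methylpent-2-en-1-yl acetate
Product: 34 (1R,2S,7aS)-1-[(3Z)-5-(acetyloxy)-4-methylpent-3-en-1-yl]-1,7,7,7a-tetramethyl-2,3,5,6,7,7a-hexahydro-1H-indene-2-carboxylic acid
Conditions: NaClO2, NaH2PO4, 2-methylbut-2-ene, t-BuOH/H2O, 0 °C to rt
Reagents that add atoms: sodium chlorite, [Na+].[O-]Cl=O
Why: Pinnick oxidation; chlorous acid converts the aldehyde into the acid without epimerising C2, the alkene scavenger removes hypochlorous acid before it can attack the double bonds, and the acetate is stable at the buffered pH.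

Compound list
1 | ethyl 5-oxohexanoate | CCOC(=O)CCCC(C)=O | starting material
2 | ethyl 5-methylhex-5-enoate | CCOC(=O)CCCC(C)=C | intermediate
3 | 5-methylhex-5-enal | O=CCCCC(C)=C | intermediate
4 | 2-(triphenylphosphoranylidene)propanal | CC(C=O)=P(c1ccccc1)(c1ccccc1)c1ccccc1 | starting material
5 | (2E)-2,7-dimethylocta-2,7-dienal | O=C/C(C)=C/CCCC(C)=C | intermediate
6 | ethynyltrimethylsilane | C#C[Si](C)(C)C | starting material
7 | (3R,4E)-4,9-dimethyl-1-(trimethylsilyl)deca-4,9-dien-1-yn-3-ol | C[Si](C)(C)C#C[C@H](O)/C(C)=C/CCCC(C)=C | intermediate (not isolated)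
8 | (3S,4E)-4,9-dimethyldeca-4,9-dien-1-yn-3-ol | C#C[C@H](O)/C(C)=C/CCCC(C)=C | intermediate
9 | (3S,4E)-4,9-dimethyldeca-4,9-dien-1-yn-3-yl 2,2-dimethylpropanoate | C#C[C@H](OC(=O)C(C)(C)C)/C(C)=C/CCCC(C)=C | intermediate
10 | (3S)-4-methyl-3-(4-methylpent-4-en-1-yl)cyclopenta-1,4-dien-1-yl 2,2-dimethylpropanoate | CC1=CC(OC(=O)C(C)(C)C)=C[C@@H]1CCCC(C)=C | intermediate (not isolated)
11 | (4S)-3-methyl-4-(4-methylpent-4-en-1-yl)cyclopent-2-en-1-one | C=C(C)CCC[C@H]1CC(=O)C=C1C | intermediate
12 | (4S)-2-iodo-3-methyl-4-(4-methylpent-4-en-1-yl)cyclopent-2-en-1-one | C=C(C)CCC[C@H]1CC(=O)C(I)=C1C | intermediate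
13 | tert-butyldimethyl(prop-2-en-1-yloxy)silane | C=CCO[Si](C)(C)C(C)(C)C | starting material
14 | 9-[3-(tert-butyldimethylsilyloxy)propyl]-9-borabicyclo[3.3.1]nonane | CC(C)(C)[Si](C)(C)OCCCB1C2CCCC1CCC2 | intermediate (not isolated)
15 | (4S)-2-[3-(tert-butyldimethylsilyloxy)propyl]-3-methyl-4-(4-methylpent-4-en-1-yl)cyclopent-2-en-1-one | C=C(C)CCC[C@H]1CC(=O)C(CCCO[Si](C)(C)C(C)(C)C)=C1C | intermediate
16 | (3aS,7aS)-1-[3-(tert-butyldimethylsilyloxy)propyl]-7,7,7a-trimethyloctahydro-2H-inden-2-one, cis-fused, C1 epimer mixture drawn as (1R) | CC(C)(C)[Si](C)(C)OCCC[C@H]1C(=O)C[C@@H]2CCCC(C)(C)[C@@]21C | intermediate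
17 | trimethylsilyl enol ether of 16 with the C2=C3 double bond, drawn as the (1R,3aS,7aS) epimer | CC(C)(C)[Si](C)(C)OCCC[C@H]1C(O[Si](C)(C)C)=C[C@@H]2CCCC(C)(C)[C@@]21C | intermediate (not isolated)
18 | (7aS)-1-[3-(tert-butyldimethylsilyloxy)propyl]-7,7,7a-trimethyl-1,4,5,6,7,7a-hexahydro-2H-inden-2-one, C1 epimer mixture drawn as (1R) | CC(C)(C)[Si](C)(C)OCCC[C@H]1C(=O)C=C2CCCC(C)(C)[C@@]21C | intermediate
19 | lithium enolate of 18 (cross-conjugated, C1=C2 and C3=C3a), (7aS) | [Li+].CC(C)(C)[Si](C)(C)OCCCC1=C([O-])C=C2CCCC(C)(C)[C@@]21C | intermediate (not isolated)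
20 | (1S,7aS)-1-[3-(tert-butyldimethylsilyloxy)propyl]-1,7,7,7a-tetramethyl-1,4,5,6,7,7a-hexahydro-2H-inden-2-one (C1 methyl cis to C7a methyl) | CC(C)(C)[Si](C)(C)OCCC[C@]1(C)C(=O)C=C2CCCC(C)(C)[C@@]21C | intermediate
21 | potassium dienolate of 20 (C2=C3 and C3a=C4), (1S,7aS) | [K+].CC(C)(C)[Si](C)(C)OCCC[C@]1(C)C([O-])=CC2=CCCC(C)(C)[C@@]21C | intermediate (not isolated)
22 | (1S,7aS)-1-[3-(tert-butyldimethylsilyloxy)propyl]-1,7,7,7a-tetramethyl-1,3,5,6,7,7a-hexahydro-2H-inden-2-one | CC(C)(C)[Si](C)(C)OCCC[C@]1(C)C(=O)CC2=CCCC(C)(C)[C@@]21C | intermediate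
23 | tert-butyl{3-[(1R,7aS)-1,7,7,7a-tetramethyl-2-methylidene-2,3,5,6,7,7a-hexahydro-1H-inden-1-yl]propoxy}dimethylsilane | CC(C)(C)[Si](C)(C)OCCC[C@]1(C)C(=C)CC2=CCCC(C)(C)[C@@]21C | intermediate
24 | 3-[(1R,7aS)-1,7,7,7a-tetramethyl-2-methylidene-2,3,5,6,7,7a-hexahydro-1H-inden-1-yl]propan-1-ol | OCCC[C@]1(C)C(=C)CC2=CCCC(C)(C)[C@@]21C | intermediate
25 | 3-[(1R,7aS)-1,7,7,7a-tetramethyl-2-methylidene-2,3,5,6,7,7a-hexahydro-1H-inden-1-yl]propanal | O=CCC[C@]1(C)C(=C)CC2=CCCC(C)(C)[C@@]21C | intermediate
26 | ethyl 2-[bis(2,2,2-trifluoroethoxy)phosphoryl]propanoate | CCOC(=O)C(C)P(=O)(OCC(F)(F)F)OCC(F)(F)F | starting material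
27 | ethyl (2Z)-2-methyl-5-[(1R,7aS)-1,7,7,7a-tetramethyl-2-methylidene-2,3,5,6,7,7a-hexahydro-1H-inden-1-yl]pent-2-enoate | CCOC(=O)/C(C)=C\CC[C@]1(C)C(=C)CC2=CCCC(C)(C)[C@@]21C | intermediate
28 | (2Z)-2-methyl-5-[(1R,7aS)-1,7,7,7a-tetramethyl-2-methylidene-2,3,5,6,7,7a-hexahydro-1H-inden-1-yl]pent-2-en-1-ol | OC/C(C)=C\CC[C@]1(C)C(=C)CC2=CCCC(C)(C)[C@@]21C | intermediate
29 | (2Z)-2-methyl-5-[(1R,7aS)-1,7,7,7a-tetramethyl-2-methylidene-2,3,5,6,7,7a-hexahydro-1H-inden-1-yl]pent-2-en-1-yl acetate | CC(=O)OC/C(C)=C\CC[C@]1(C)C(=C)CC2=CCCC(C)(C)[C@@]21C | intermediate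
30 | 9-BBN adduct of 29 (boron on the new C2 methylene, cis to the side chain) | CC(=O)OC/C(C)=C\CC[C@]1(C)[C@H](CB3C4CCCC3CCC4)CC2=CCCC(C)(C)[C@@]21C | intermediate (not isolated)
31 | (2Z)-5-[(1R,2R,7aS)-2-(hydroxymethyl)-1,7,7,7a-tetramethyl-2,3,5,6,7,7a-hexahydro-1H-inden-1-yl]-2-methylpent-2-en-1-yl acetate | CC(=O)OC/C(C)=C\CC[C@]1(C)[C@H](CO)CC2=CCCC(C)(C)[C@@]21C | intermediate
32 | (2Z)-5-[(1R,2R,7aS)-2-formyl-1,7,7,7a-tetramethyl-2,3,5,6,7,7a-hexahydro-1H-inden-1-yl]-2-methylpent-2-en-1-yl acetate | CC(=O)OC/C(C)=C\CC[C@]1(C)[C@H](C=O)CC2=CCCC(C)(C)[C@@]21C | intermediate (not isolated)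
33 | (2Z)-5-[(1R,2S,7aS)-2-formyl-1,7,7,7a-tetramethyl-2,3,5,6,7,7a-hexahydro-1H-inden-1-yl]-2-methylpent-2-en-1-yl acetate | CC(=O)OC/C(C)=C\CC[C@]1(C)[C@@H](C=O)CC2=CCCC(C)(C)[C@@]21C | intermediate
34 | (1R,2S,7aS)-1-[(3Z)-5-(acetyloxy)-4-methylpent-3-en-1-yl]-1,7,7,7a-tetramethyl-2,3,5,6,7,7a-hexahydro-1H-indene-2-carboxylic acid | CC(=O)OC/C(C)=C\CC[C@]1(C)[C@@H](C(=O)O)CC2=CCCC(C)(C)[C@@]21C | target

Total step count: 21. Longest linear sequence: 21 steps, from 1 to 34.

Steps most likely to fail

Step 9. The ring closure may be outrun by premature reduction of the tertiary radical, by isomerisation of the alkene, or by a 1,5-hydrogen shift from the ring carbon that carries the tether. The fallback makes the same radical without a metal hydride and sets out from 15. Hydration of the isopropenyl group (Co(acac)2, PhSiH3, O2, THF, rt) should give the tertiary alcohol (4S)-2-[3-(tert-butyldimethylsilyloxy)propyl]-4-(4-hydroxy-4-methylpentyl)-3-methylcyclopent-2-en-1-one F1. Acylation with methyl chlorooxoacetate (Et3N, DMAP, CH2Cl2) gives the mixed methyl oxalate of this alcohol F2, and one equivalent of CsOH in THF/H2O hydrolyses it to the caesium oxalate F3. Visible-light photoredox catalysis (Ir[dF(CF3)ppy]2(dtbbpy)PF6, DME/DMF/H2O, blue light) then expels two molecules of CO2; the tertiary radical cyclises onto the enone as before and the route is rejoined at 16.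

Step 11. Deprotonation may occur at the γ-methylene C4 instead of the hindered C1–H, which would divert methylation to C3, or iodomethane may attack the bottom face. The fallback quaternises C1 before the dehydrogenation and sets out from 16. Thermodynamic silylation (Me3SiI, HN(SiMe3)2, CH2Cl2) gives the tetrasubstituted C1=C2 trimethylsilyl enol ether of 16 F4, freed from its regioisomer by chromatography. MeLi in THF regenerates the regiodefined lithium enolate, and MeI then gives the saturated ketone (1S,3aS,7aR)-1-[3-(tert-butyldimethylsilyloxy)propyl]-1,7,7,7a-tetramethyloctahydro-2H-inden-2-one F5. Kinetic silylation at C3 (LiN(i-Pr)2, Me3SiCl) gives the C2=C3 trimethylsilyl enol ether of that ketone F6, and Pd(OAc)2 in MeCN converts it into 20, where the route is rejoined.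

Step 13. Addition to the ketone flanked by a quaternary carbon may be slow, and the Lewis-acidic medium may pull the C3a=C4 bond back into conjugation before methylenation. The fallback replaces the one-step methylenation by a two-step Peterson olefination and sets out from 22. The organocerium reagent from Me3SiCH2Li and CeCl3 (THF, −78 °C) is nucleophilic but barely basic and should add to C2 to give the tertiary β-hydroxysilane (1S,2R,7aS)-1-[3-(tert-butyldimethylsilyloxy)propyl]-1,7,7,7a-tetramethyl-2-[(trimethylsilyl)methyl]-2,3,5,6,7,7a-hexahydro-1H-inden-2-ol F7, whose C2 configuration is immaterial. KH in THF then induces syn-elimination of the silanolate and delivers 23, where the route is rejoined.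

Further compounds
F1 | step 9 | (4S)-2-[3-(tert-butyldimethylsilyloxy)propyl]-4-(4-hydroxy-4-methylpentyl)-3-methylcyclopent-2-en-1-one | CC(C)(O)CCC[C@H]1CC(=O)C(CCCO[Si](C)(C)C(C)(C)C)=C1C
F2 | step 9 | 5-[(1S)-3-[3-(tert-butyldimethylsilyloxy)propyl]-2-methyl-4-oxocyclopent-2-en-1-yl]-2-methylpentan-2-yl methyl oxalate | COC(=O)C(=O)OC(C)(C)CCC[C@H]1CC(=O)C(CCCO[Si](C)(C)C(C)(C)C)=C1C
F3 | step 9 | caesium 2-({5-[(1S)-3-[3-(tert-butyldimethylsilyloxy)propyl]-2-methyl-4-oxocyclopent-2-en-1-yl]-2-methylpentan-2-yl}oxy)-2-oxoacetate | [Cs+].[O-]C(=O)C(=O)OC(C)(C)CCC[C@H]1CC(=O)C(CCCO[Si](C)(C)C(C)(C)C)=C1C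
F4 | step 11 | C1=C2 trimethylsilyl enol ether of 16 | CC(C)(C)[Si](C)(C)OCCCC1=C(O[Si](C)(C)C)C[C@@H]2CCCC(C)(C)[C@@]21C
F5 | step 11 | (1S,3aS,7aR)-1-[3-(tert-butyldimethylsilyloxy)propyl]-1,7,7,7a-tetramethyloctahydro-2H-inden-2-one | CC(C)(C)[Si](C)(C)OCCC[C@]1(C)C(=O)C[C@@H]2CCCC(C)(C)[C@@]21C
F6 | step 11 | C2=C3 trimethylsilyl enol ether of F5 | CC(C)(C)[Si](C)(C)OCCC[C@]1(C)C(O[Si](C)(C)C)=C[C@@H]2CCCC(C)(C)[C@@]21C
F7 | step 13 | (1S,2R,7aS)-1-[3-(tert-butyldimethylsilyloxy)propyl]-1,7,7,7a-tetramethyl-2-[(trimethylsilyl)methyl]-2,3,5,6,7,7a-hexahydro-1H-inden-2-ol | CC(C)(C)[Si](C)(C)OCCC[C@]1(C)[C@@](O)(C[Si](C)(C)C)CC2=CCCC(C)(C)[C@@]21C
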